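The data were computed with constants of no real substance, noise included.

Late in the earlier runs the target flattens far below the partner charged. At 8.00 h it stands at 16.8%, 15.8% and 16.3% with 1 equiv, 0.50 equiv and 2 equiv of second substrate, a mean of 16.3%. With 1.2 equiv of partner it reads 18.8%.

| run | time / h | target / % |
|---|---|---|
| west | 0.500 | 4.5 |
| west | 0.833 | 8.1 |
| west | 1.33 | 9.4 |
| west | 2.00 | 12.3 |
| west | 3.00 | 14.1 |
| west | 5.00 | 14.5 |
| west | 8.00 | 16.8 |
| north-west | 0.417 | 4.4 |
| north-west | 1.00 | 8.4 |
| north-west | 2.00 | 11.8 |
| north-west | 3.00 | 13.6 |
| north-west | 4.00 | 14.4 |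
| north-west | 6.00 | 15.8 |
| north-west | 8.00 | 15.8 |
| south-east | 1.00 | 8.3 |
| south-east | 2.00 | 12.2 |
| south-east | 3.00 | 13.4 |
| south-east | 4.00 | 14.5 |
| south-east | 5.00 | 15.9 |
| south-east | 6.00 | 15.0 |
| south-east | 8.00 | 16.3 |
| east | 0.667 | 8.5 |
| east | 2.00 | 15.4 |
| east | 3.00 | 16.9 |
| east | 5.00 | 19.0 |
| east | 8.00 | 18.8 |

(readings scatter by 0.5 percentage points)

- the best flask by amount of target, in percent of the starting material charged; "all alike" if 1.5 percentage points covers them all (spring / dawn / noon / autumn / all alike)
- amount of target at the end, in percent of the starting material charged, spring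
- amount of target at the end, in percent of the starting material charged, dawn
- amount of target at the end, in percent of the starting material charged, noon
- amount of target at the end, in percent of the starting material charged, autumn



| setting | west | north-west | south-east | east | spring | dawn | noon | autumn |
|---|---|---|---|---|---|---|---|---|
| starting material | 0.20 M | 0.20 M | 0.20 M | 0.20 M | 0.20 M | 0.20 M | 0.20 M | 0.20 M (fed, over 2.5 h) |
| partner | 0.80 equiv | 0.80 equiv | 0.80 equiv | 1.2 equiv | 0.800 equiv (fed, over 2.5 h) | 0.800 equiv | 0.800 equiv (fed, over 15 min) | 0.800 equiv |
| second substrate | 1 equiv | 0.50 equiv | 2 equiv | 1 equiv | 1.00 equiv | 1.00 equiv | 1.00 equiv | 1.00 equiv |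
| remark | run made earlier | run made earlier | run made earlier | run made earlier | all else is in the flask from the start; the feed brings no volume worth counting | everything together at the start | all else is in the flask from the start; the feed brings no volume worth counting | all else is in the flask from the start; the feed brings no volume worth counting |
| time |  |  |  |  | 12 h | 12 h | 12 h | 12 h |

Follow one partner molecule at a fork: starting material captures it, or another partner destroys it. The extra partner of the east run became target with a chance s = 6.25%, a reading with the scatter of the runs. If capture is first order in partner and the loss second order, the chance at partner level B is E/(E+B). Setting this equal to s at the mean charge of 1.00 equiv gives E = 0.0667 equiv, the even level, where both exits are equally likely.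

The recipes now read row by row, in this reckoning. Dawn opens at a chance of 7.69%, and summing the chance as partner falls gives E·ln(one plus charge/E) = 17.1%. Noon's feed lasts 15 min, against 2.5 h in spring, so noon reads as dawn. The two-hour readings give a capture constant of 0.280 h⁻¹, a reading with their scatter. Spring's feed is then reckoned to balance at B = 0.245 equiv, a chance of 21.4%, and the reckoned feed plus tail give 22.2%. During its feed, autumn has on average 0.5 of its starting material charged, so this reckoning takes E times that share, and the sum gives 10.7%.

The forecast names spring: 21.5% for spring, 16.8% for dawn, 17.6% for noon and 10.5% for autumn, on the ground that “Feeding partner keeps B low, which favours capture.”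

The flasks give 18.4% in spring, 15.9% at dawn, 16.2% at noon and 11.3% in autumn, so spring is best, by 2.2 percentage points over noon.

    2 partner → homo dimer (k = 3.56 M⁻¹ h⁻¹)
    second substrate + partner → second product (k = 0.0183 M⁻¹ h⁻¹)
    starting material + partner ⇌ target (K = 17.0 M⁻¹, k = 0.891 M⁻¹ h⁻¹)

The even-level reckoning stands 3.8 points above spring and 1.2 points above dawn. Spring's answer has moved by 5 points at 0.419 equiv or 1.43 equiv of partner. E was read across 0.50 equiv to 2 equiv of second substrate and holds no term for it, so the same reckoning gives the same 22.2% for the neighbour, spring with 0.600 equiv. That neighbour gives 18.4%, against 18.4% for spring. Its second product at 12.0 h is 7.74 × 10⁻⁴ M, against 0.00129 M in spring.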